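The carbocycle (C4a, C5, C6, C7, C8, C8a; isochromene numbering, ring oxygen O2) is read as an unzipped 7‑oxanorbornene. The C7 hydroxyl oxygen is a former furan oxygen, C7 and C4a are the furan α‑carbons, and C6 is its silyloxy‑bearing β‑carbon. A bis(oxazoline)copper‑catalysed Diels–Alder reaction of a 3‑silyloxyfuran, already carrying the side chain as an enynyl group, with an (E)‑3‑acetoxyacryloyl imide forms C7–C8 and C4a–C8a together. It sets both ring stereocentres, because exo‑acetoxy syn to the oxygen bridge gives the cis‑diol. Chlorination and E1cB opening of the bridge later unveil the hydroxy chloroenone, and a 6‑endo cycloisomerisation closes the pyran.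

Key step: step 12

Remark (assumption): the sense of induction in step 12 is taken from the square‑planar chelate model of the copper–imide complex; should it prove opposite, the (R,R)‑ligand is used.
Remark: the lactate‑derived carbon in 9, 12, 13, 14 and 15 is stereorandom (15 is a pair of epimers); it becomes sp2 in step 9, so racemic ethyl lactate is used.

Step 1
Reactants: 1 (2S,3S)-2-hydroxy-3-methylpentanoic acid
Product: 2 (2S,3S)-2-hydroxy-N-methoxy-N,3-dimethylpentanamide
Conditions: MeNHOMe·HCl, EDC·HCl, HOBt (cat.), N-methylmorpholine, CH2Cl2, 0 °C → rt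
Reagents that add atoms: N,O-dimethylhydroxylamine hydrochloride, CNOC.Cl
Why: Carbodiimide amide coupling of the α‑hydroxy acid gives the Weinreb amide without touching the two stereocentres, which are the side‑chain carbinol and methyl centres bought with 1.

Step 2
Reactants: 2 (2S,3S)-2-hydroxy-N-methoxy-N,3-dimethylpentanamide; 3 (E)-1,2-bis(tributylstannyl)ethene
Product: 5 (1E,4S,5S)-4-hydroxy-5-methyl-1-(tributylstannyl)hept-1-en-3-one, via stannylvinyllithium 4 (not isolated)
Conditions: 2, i-PrMgCl (1.0 equiv), THF, −20 °C; 3, n-BuLi, THF, −78 °C; combine, −78 → −20 °C; H2O quench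
Reagents that add atoms: none
Why: Tin–lithium exchange gives the E‑vinyllithium with retention, and Weinreb ketone synthesis stops at the ketone through the chelated tetrahedral adduct, the magnesium alkoxide shielding the α‑centre from enolisation.

Step 3
Reactants: 5 (1E,4S,5S)-4-hydroxy-5-methyl-1-(tributylstannyl)hept-1-en-3-one
Product: 6 (1E,3R,4S,5S)-3,5-dimethyl-1-(tributylstannyl)hept-1-ene-3,4-diol
Conditions: MeMgBr (3 equiv), THF, −78 °C
Reagents that add atoms: methylmagnesium bromide, C[Mg]Br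
Why: Cram‑chelate‑controlled Grignard 1,2‑addition through the five‑membered magnesium alkoxide–ketone chelate delivers methyl anti to the sec‑butyl group and should set the tertiary carbinol as 3R.

Step 4
Reactants: 6 (1E,3R,4S,5S)-3,5-dimethyl-1-(tributylstannyl)hept-1-ene-3,4-diol
Product: 7 (1E,3R,4S,5S)-1-iodo-3,5-dimethylhept-1-ene-3,4-diol
Conditions: I2, CH2Cl2, 0 °C
Reagents that add atoms: iodine, II
Why: Iododestannylation proceeds with retention of the E geometry and tolerates the free diol.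

Step 5
Reactants: 8 ethyl lactate (racemic)
Product: 9 2-hydroxy-N-methoxy-N-methylpropanamide (racemic)
Conditions: MeNHOMe·HCl, i-PrMgCl, THF, −20 → 0 °C
Reagents that add atoms: N,O-dimethylhydroxylamine hydrochloride, CNOC.Cl
Why: Aminolysis of the ester by the magnesium amide of N,O‑dimethylhydroxylamine is the standard Weinreb amide formation from lactate esters.

Step 6
Reactants: 9 2-hydroxy-N-methoxy-N-methylpropanamide; 10 1,4-bis(trimethylsilyl)buta-1,3-diyne
Product: 12 2-hydroxy-7-(trimethylsilyl)hepta-4,6-diyn-3-one (racemic), via lithium diynide 11 (not isolated)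
Conditions: 10, MeLi·LiBr, Et2O/THF, rt; 9, i-PrMgCl (1.0 equiv), THF, −20 °C; combine, −78 °C; H2O quench
Reagents that add atoms: none
Why: Mono‑desilylation of the bis‑silyl diyne by methyllithium gives the lithium diynide, which acylates the Weinreb amide once (Weinreb ketone synthesis).

Step 7
Reactants: 12 2-hydroxy-7-(trimethylsilyl)hepta-4,6-diyn-3-one
Product: 13 2-methyl-5-[(trimethylsilyl)ethynyl]furan-3(2H)-one (racemic)
Conditions: Et2NH, EtOH, 0 °C → rt; then AcOH
Reagents that add atoms: none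
Why: Amine‑mediated cyclisation of an α'‑hydroxy ynone to a furan‑3(2H)‑one: conjugate addition of Et2NH to the ynone β‑carbon, then intramolecular O‑addition and loss of the amine, the distal silylalkyne staying as the 5‑substituent.

Step 8
Reactants: 13 2-methyl-5-[(trimethylsilyl)ethynyl]furan-3(2H)-one; 7 (1E,3R,4S,5S)-1-iodo-3,5-dimethylhept-1-ene-3,4-diol
Product: 15 5-[(3E,5R,6S,7S)-5,6-dihydroxy-5,7-dimethylnon-3-en-1-yn-1-yl]-2-methylfuran-3(2H)-one, via ethynylfuranone 14 (not isolated)
Conditions: PdCl2(PPh3)2 (5 mol%), CuI (10 mol%), CsF, Et3N, MeOH/THF (degassed), rt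
Reagents that add atoms: none
Why: Sonogashira coupling with in situ fluoride desilylation keeps the sensitive terminal alkyne at low concentration and joins it to the vinyl iodide with retention of the E geometry.

Step 9
Reactants: 15 5-[(3E,5R,6S,7S)-5,6-dihydroxy-5,7-dimethylnon-3-en-1-yn-1-yl]-2-methylfuran-3(2H)-one
Product: 16 triethyl({5-[(3E,5R,6S,7S)-5,7-dimethyl-5,6-bis(triethylsilyloxy)non-3-en-1-yn-1-yl]-2-methylfuran-3-yl}oxy)silane
Conditions: TESOTf (3.5 equiv), Et3N, CH2Cl2, −78 → 0 °C; used directly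
Reagents that add atoms: triethylsilyl trifluoromethanesulfonate, CC[Si](CC)(CC)OS(=O)(=O)C(F)(F)F
Why: Soft enolisation and O‑silylation at the only enolisable position aromatises the furanone to the 3‑silyloxyfuran diene and at the same time masks both side‑chain hydroxyls as triethylsilyl ethers.

Step 10
Reactants: 17 propiolic acid; 18 oxazolidin-2-one
Product: 19 3-propioloyloxazolidin-2-one
Conditions: DCC, DMAP (cat.), CH2Cl2, 0 °C
Reagents that add atoms: none
Why: Carbodiimide‑mediated N‑acylation of the oxazolidinone gives the ynoyl imide.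

Step 11
Reactants: 19 3-propioloyloxazolidin-2-one
Product: 20 3-[(E)-3-acetoxyacryloyl]oxazolidin-2-one
Conditions: AcOH, N-methylmorpholine (10 mol%), CH2Cl2, rt
Reagents that add atoms: acetic acid, CC(=O)O
Why: Amine‑catalysed conjugate addition of a carboxylic acid to an ynoyl acceptor gives the β‑acyloxy acrylic derivative as the thermodynamically preferred E isomer.

Step 12
Reactants: 16 triethyl({5-[(3E,5R,6S,7S)-5,7-dimethyl-5,6-bis(triethylsilyloxy)non-3-en-1-yn-1-yl]-2-methylfuran-3-yl}oxy)silane; 20 3-[(E)-3-acetoxyacryloyl]oxazolidin-2-one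
Product: 21 (1S,4S,5S,6S)-4-[(3E,5R,6S,7S)-5,7-dimethyl-5,6-bis(triethylsilyloxy)non-3-en-1-yn-1-yl]-1-methyl-5-(2-oxooxazolidine-3-carbonyl)-2-(triethylsilyloxy)-7-oxabicyclo[2.2.1]hept-2-en-6-yl acetate (5-endo imide, 6-exo acetate)
Conditions: [Cu((S,S)-t-Bu-box)](SbF6)2 (10 mol%; t-Bu-box = 2,2'-(propane-2,2-diyl)bis(4-tert-butyl-4,5-dihydrooxazole)), 4 Å MS, CH2Cl2, −78 → −40 °C; cold filtration through Et3N-deactivated silica
Reagents that add atoms: none
Why: The imide binds the divalent copper centre as a planar s‑cis chelate and the electron‑rich furan adds across its C=C in a concerted, asynchronous normal‑demand [4+2] cycloaddition (Diels–Alder), the silyloxy‑activated C7 terminus bonding to the electrophilic β‑carbon C8 and C4a to C8a. The closest known reaction types are the bis(oxazoline)copper‑catalysed Diels–Alder reaction of furan with acryloyl oxazolidinones and the cycloadditions of 3‑alkoxy‑ and 3‑silyloxyfurans. The six‑membered carbocycle is closed by suprafacial [4+2] ring closure, which at the same time creates the oxygen‑bridged 7‑oxabicyclo[2.2.1]heptene. C8 is set by the catalyst, whose tert‑butyl group blocks the Cα‑Si face so that the diene should add to the Cα‑Re face; C7 follows from the bicyclic constraint together with the endo orientation of the imide carbonyl, which puts the acetoxy group exo, syn to the oxygen bridge, and so gives the cis C7–O/C8–O relation, while the centres at C4a and C8a are transient. The step needs regio‑, endo‑ and chemoselectivity: regiochemistry should be secured by the C6 silyloxy group and the chelated imide, endo selectivity by secondary overlap with the imide carbonyl at low temperature, and the isolated enyne and silyl ethers are not expected to react.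

Step 13
Reactants: 21 the Diels–Alder adduct
Product: 22 (1S,4R,5S,6S)-4-[(3E,5R,6S,7S)-5,7-dimethyl-5,6-bis(triethylsilyloxy)non-3-en-1-yn-1-yl]-5-(hydroxymethyl)-1-methyl-2-(triethylsilyloxy)-7-oxabicyclo[2.2.1]hept-2-en-6-ol
Conditions: LiAlH4, THF, −78 → 0 °C; Rochelle salt work-up
Reagents that add atoms: none
Why: Hydride reduction converts the imide to the primary alcohol and cleaves the acetate, while the silyl enol ether keeps the C6 carbonyl masked and the bridge intact.

Step 14
Reactants: 22 the bicyclic diol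
Product: 23 (1S,4S,5S,6S)-4-[(3E,5R,6S,7S)-5,7-dimethyl-5,6-bis(triethylsilyloxy)non-3-en-1-yn-1-yl]-6-hydroxy-1-methyl-2-(triethylsilyloxy)-7-oxabicyclo[2.2.1]hept-2-ene-5-carbaldehyde
Conditions: [Cu(MeCN)4]OTf (5 mol%), 2,2'-bipyridine, TEMPO, N-methylimidazole, air, MeCN, rt
Reagents that add atoms: none
Why: Copper/TEMPO aerobic oxidation is selective for the primary over the hindered secondary alcohol and runs under non‑acidic conditions that spare the silyl enol ether.

Step 15
Reactants: 23 the hydroxy aldehyde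
Product: 24 (1S,4S,5S,6S)-4-[(3E,5R,6S,7S)-5,7-dimethyl-5,6-bis(triethylsilyloxy)non-3-en-1-yn-1-yl]-1-methyl-2,6-bis(triethylsilyloxy)-7-oxabicyclo[2.2.1]hept-2-ene-5-carbaldehyde
Conditions: TESCl, imidazole, DMF, 0 °C
Reagents that add atoms: chlorotriethylsilane, CC[Si](CC)(CC)Cl
Why: Silylation turns the C8 hydroxyl into a poor leaving group and removes it as a competing nucleophile in the pyran closure.

Step 16
Reactants: 24 the silyloxy aldehyde
Product: 26 (4E,5S,6S)-2-chloro-3-[(3E,5R,6S,7S)-5,7-dimethyl-5,6-bis(triethylsilyloxy)non-3-en-1-yn-1-yl]-6-hydroxy-4-(hydroxymethylidene)-6-methyl-5-(triethylsilyloxy)cyclohex-2-en-1-one (mobile enol tautomer of the 4-formyl compound), via chloro ketone 25 (not isolated)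
Conditions: NCS, THF, −78 → 0 °C; then DBU, 0 °C; pH 5 buffer work-up
Reagents that add atoms: N-chlorosuccinimide, O=C1CCC(=O)N1Cl
Why: Electrophilic α‑chlorination of the silyl enol ether places chlorine on C5 and frees the C6 ketone, whose enolate then expels the strained bridging alkoxide by E1cB β‑elimination (the known opening of 7‑oxanorbornanones), giving the α‑chloroenone and the C7 hydroxyl with the C7–O bond untouched, after which the formyl group enolises to the vinylogous acid.

Step 17
Reactants: 26 the vinylogous acid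
Product: 27 (7S,8S)-5-chloro-3-[(1E,3R,4S,5S)-3,5-dimethyl-3,4-bis(triethylsilyloxy)hept-1-en-1-yl]-7-hydroxy-7-methyl-8-(triethylsilyloxy)-7,8-dihydro-6H-isochromen-6-one
Conditions: Ph3PAuNTf2 (5 mol%), CH2Cl2, 0 °C
Reagents that add atoms: none
Why: Monovalent gold activates the alkyne for 6‑endo‑dig attack by the formyl/enol oxygen, the cycloisomerisation known from 2‑alkynylbenzaldehydes, and loss of the vinylogous acid proton gives the neutral pyran directly.

Step 18
Reactants: 27 the tris(triethylsilyl) ether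
Product: 28 (7S,8S)-5-chloro-3-[(1E,3R,4S,5S)-3,4-dihydroxy-3,5-dimethylhept-1-en-1-yl]-7,8-dihydroxy-7-methyl-7,8-dihydro-6H-isochromen-6-one
Conditions: HF·pyridine, pyridine, THF, 0 °C → rt
Reagents that add atoms: none
Why: Buffered fluoride desilylation removes the three triethylsilyl ethers without acid strong enough to ionise the allylic C8 or side‑chain carbinols.

Compound list

1 | (2S,3S)-2-hydroxy-3-methylpentanoic acid | CC[C@H](C)[C@H](O)C(=O)O | starting material
2 | (2S,3S)-2-hydroxy-N-methoxy-N,3-dimethylpentanamide | CC[C@H](C)[C@H](O)C(=O)N(C)OC | intermediate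
3 | (E)-1,2-bis(tributylstannyl)ethene | CCCC[Sn](CCCC)(CCCC)/C=C/[Sn](CCCC)(CCCC)CCCC | starting material
4 | (E)-2-(tributylstannyl)vinyllithium | [Li]/C=C/[Sn](CCCC)(CCCC)CCCC | intermediate (not isolated)
5 | (1E,4S,5S)-4-hydroxy-5-methyl-1-(tributylstannyl)hept-1-en-3-one | CC[C@H](C)[C@H](O)C(=O)/C=C/[Sn](CCCC)(CCCC)CCCC | intermediate
6 | (1E,3R,4S,5S)-3,5-dimethyl-1-(tributylstannyl)hept-1-ene-3,4-diol | CC[C@H](C)[C@H](O)[C@](C)(O)/C=C/[Sn](CCCC)(CCCC)CCCC | intermediate
7 | (1E,3R,4S,5S)-1-iodo-3,5-dimethylhept-1-ene-3,4-diol | CC[C@H](C)[C@H](O)[C@](C)(O)/C=C/I | intermediate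
8 | ethyl lactate (racemic) | CCOC(=O)C(C)O | starting material
9 | 2-hydroxy-N-methoxy-N-methylpropanamide (racemic) | CC(O)C(=O)N(C)OC | intermediate
10 | 1,4-bis(trimethylsilyl)buta-1,3-diyne | C[Si](C)(C)C#CC#C[Si](C)(C)C | starting material
11 | lithium 4-(trimethylsilyl)buta-1,3-diyn-1-ide | [Li]C#CC#C[Si](C)(C)C | intermediate (not isolated)
12 | 2-hydroxy-7-(trimethylsilyl)hepta-4,6-diyn-3-one (racemic) | CC(O)C(=O)C#CC#C[Si](C)(C)C | intermediate
13 | 2-methyl-5-[(trimethylsilyl)ethynyl]furan-3(2H)-one (racemic) | CC1OC(C#C[Si](C)(C)C)=CC1=O | intermediate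
14 | 5-ethynyl-2-methylfuran-3(2H)-one (racemic) | CC1OC(C#C)=CC1=O | intermediate (not isolated)
15 | 5-[(3E,5R,6S,7S)-5,6-dihydroxy-5,7-dimethylnon-3-en-1-yn-1-yl]-2-methylfuran-3(2H)-one (both C2 epimers) | CC[C@H](C)[C@H](O)[C@](C)(O)/C=C/C#CC1=CC(=O)C(C)O1 | intermediate
16 | triethyl({5-[(3E,5R,6S,7S)-5,7-dimethyl-5,6-bis(triethylsilyloxy)non-3-en-1-yn-1-yl]-2-methylfuran-3-yl}oxy)silane | CC[C@H](C)[C@H](O[Si](CC)(CC)CC)[C@](C)(O[Si](CC)(CC)CC)/C=C/C#Cc1cc(O[Si](CC)(CC)CC)c(C)o1 | intermediate
17 | propiolic acid | C#CC(=O)O | starting material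
18 | oxazolidin-2-one | O=C1NCCO1 | starting material
19 | 3-propioloyloxazolidin-2-one | C#CC(=O)N1CCOC1=O | intermediate
20 | 3-[(E)-3-acetoxyacryloyl]oxazolidin-2-one | CC(=O)O/C=C/C(=O)N1CCOC1=O | intermediate
21 | (1S,4S,5S,6S)-4-[(3E,5R,6S,7S)-5,7-dimethyl-5,6-bis(triethylsilyloxy)non-3-en-1-yn-1-yl]-1-methyl-5-(2-oxooxazolidine-3-carbonyl)-2-(triethylsilyloxy)-7-oxabicyclo[2.2.1]hept-2-en-6-yl acetate | CC(=O)O[C@H]1[C@H](C(=O)N2CCOC2=O)[C@]3(C#C/C=C/[C@@](C)(O[Si](CC)(CC)CC)[C@@H](O[Si](CC)(CC)CC)[C@@H](C)CC)C=C(O[Si](CC)(CC)CC)[C@@]1(C)O3 | intermediate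
22 | (1S,4R,5S,6S)-4-[(3E,5R,6S,7S)-5,7-dimethyl-5,6-bis(triethylsilyloxy)non-3-en-1-yn-1-yl]-5-(hydroxymethyl)-1-methyl-2-(triethylsilyloxy)-7-oxabicyclo[2.2.1]hept-2-en-6-ol | O[C@H]1[C@H](CO)[C@]3(C#C/C=C/[C@@](C)(O[Si](CC)(CC)CC)[C@@H](O[Si](CC)(CC)CC)[C@@H](C)CC)C=C(O[Si](CC)(CC)CC)[C@@]1(C)O3 | intermediate
23 | (1S,4S,5S,6S)-4-[(3E,5R,6S,7S)-5,7-dimethyl-5,6-bis(triethylsilyloxy)non-3-en-1-yn-1-yl]-6-hydroxy-1-methyl-2-(triethylsilyloxy)-7-oxabicyclo[2.2.1]hept-2-ene-5-carbaldehyde | O[C@H]1[C@H](C=O)[C@]3(C#C/C=C/[C@@](C)(O[Si](CC)(CC)CC)[C@@H](O[Si](CC)(CC)CC)[C@@H](C)CC)C=C(O[Si](CC)(CC)CC)[C@@]1(C)O3 | intermediate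
24 | (1S,4S,5S,6S)-4-[(3E,5R,6S,7S)-5,7-dimethyl-5,6-bis(triethylsilyloxy)non-3-en-1-yn-1-yl]-1-methyl-2,6-bis(triethylsilyloxy)-7-oxabicyclo[2.2.1]hept-2-ene-5-carbaldehyde | CC[Si](CC)(CC)O[C@H]1[C@H](C=O)[C@]3(C#C/C=C/[C@@](C)(O[Si](CC)(CC)CC)[C@@H](O[Si](CC)(CC)CC)[C@@H](C)CC)C=C(O[Si](CC)(CC)CC)[C@@]1(C)O3 | intermediate
25 | chloro ketone: 24 with the C2 silyl enol ether replaced by C2=O and C3–Cl (C3 epimer not defined, other centres as in 24) | CC[Si](CC)(CC)O[C@H]1[C@H](C=O)[C@]3(C#C/C=C/[C@@](C)(O[Si](CC)(CC)CC)[C@@H](O[Si](CC)(CC)CC)[C@@H](C)CC)C(Cl)C(=O)[C@@]1(C)O3 | intermediate (not isolated)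
26 | (4E,5S,6S)-2-chloro-3-[(3E,5R,6S,7S)-5,7-dimethyl-5,6-bis(triethylsilyloxy)non-3-en-1-yn-1-yl]-6-hydroxy-4-(hydroxymethylidene)-6-methyl-5-(triethylsilyloxy)cyclohex-2-en-1-one | CC[C@H](C)[C@H](O[Si](CC)(CC)CC)[C@](C)(O[Si](CC)(CC)CC)/C=C/C#CC1=C(Cl)C(=O)[C@@](C)(O)[C@@H](O[Si](CC)(CC)CC)/C1=C/O | intermediate
27 | (7S,8S)-5-chloro-3-[(1E,3R,4S,5S)-3,5-dimethyl-3,4-bis(triethylsilyloxy)hept-1-en-1-yl]-7-hydroxy-7-methyl-8-(triethylsilyloxy)-7,8-dihydro-6H-isochromen-6-one | CC[C@H](C)[C@H](O[Si](CC)(CC)CC)[C@](C)(O[Si](CC)(CC)CC)/C=C/C1=CC2=C(Cl)C(=O)[C@@](C)(O)[C@@H](O[Si](CC)(CC)CC)C2=CO1 | intermediate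
28 | (7S,8S)-5-chloro-3-[(1E,3R,4S,5S)-3,4-dihydroxy-3,5-dimethylhept-1-en-1-yl]-7,8-dihydroxy-7-methyl-7,8-dihydro-6H-isochromen-6-one | CC[C@H](C)[C@H](O)[C@](C)(O)/C=C/C1=CC2=C(Cl)C(=O)[C@@](C)(O)[C@@H](O)C2=CO1 | target

Total step count: 18. Longest linear sequence: 13 steps (steps 1–4, 8, 9, 12–18).

Steps most likely to fail

Step 12. The cycloaddition may suffer from poor endo/exo or facial selectivity at the two fully substituted furan termini. The Lewis acid may also divert the silyloxyfuran into a conjugate addition with silyl transfer that does not close the second bond, or open the bridge prematurely. The fallback replaces catalyst control by a covalent auxiliary whose diastereomeric adducts can be separated. It sets out from 17 and 16: propiolic acid 17 is coupled (DCC, DMAP cat.) with commercial (R)-4-benzyloxazolidin-2-one to give (R)-4-benzyl-3-propioloyloxazolidin-2-one F1, and acetic acid is added under N‑methylmorpholine catalysis to give (R)-3-[(E)-3-acetoxyacryloyl]-4-benzyloxazolidin-2-one F2. Chelate‑controlled Diels–Alder reaction of F2 with diene 16 (Me2AlCl, CH2Cl2, −78 °C) should take place on the Cα‑Re face opposite the benzyl group and give the auxiliary‑bearing adduct F3. After chromatography, LiAlH4 reduction of F3 removes auxiliary and acetate, and the route is rejoined at 22.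

Step 16. Chlorination may occur at other electron‑rich sites or more than once while the silyl enol ether is consumed, and the bridge opening of the chloro ketone may be slow or accompanied by β‑elimination of the C8 silyloxy group. The fallback moves the chlorination to the end. It sets out from 24: methanolysis of the silyl enol ether with K2CO3 in MeOH at 0 °C, with E1cB opening in the same flask, should give the chlorine‑free vinylogous acid F4. Gold‑catalysed cycloisomerisation as in step 17 then gives the 5‑unsubstituted protected azaphilone F5. Electrophilic chlorination of F5 with NCS at the nucleophilic C5 position of the vinylogous ester comes back to the route at 27.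

Step 17. The π‑acid may promote 5‑exo instead of 6‑endo closure, or ionise the allylic silyloxy and hydroxy groups. The fallback closes the pyran by addition–elimination instead of metal catalysis. It sets out from 26: pyrrolidine is added in conjugate fashion to the alkyne terminus of the ynenone (EtOH, 0 °C) to give the enaminone‑type pyrrolidine adduct F6. Mild acid (AcOH) then lets the enol oxygen attack the aminated carbon and expel pyrrolidine, coming back to the route at 27.

Further compounds

F1 | step 12 | (R)-4-benzyl-3-propioloyloxazolidin-2-one | C#CC(=O)N1[C@H](Cc2ccccc2)COC1=O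
F2 | step 12 | (R)-3-[(E)-3-acetoxyacryloyl]-4-benzyloxazolidin-2-one | CC(=O)O/C=C/C(=O)N1[C@H](Cc2ccccc2)COC1=O
F3 | step 12 | auxiliary-bearing adduct: 21 with the oxazolidinone replaced by (R)-4-benzyloxazolidin-2-one | CC(=O)O[C@H]1[C@H](C(=O)N2[C@H](Cc4ccccc4)COC2=O)[C@]3(C#C/C=C/[C@@](C)(O[Si](CC)(CC)CC)[C@@H](O[Si](CC)(CC)CC)[C@@H](C)CC)C=C(O[Si](CC)(CC)CC)[C@@]1(C)O3
F4 | step 16 | chlorine-free vinylogous acid: 26 with H in place of Cl | CC[C@H](C)[C@H](O[Si](CC)(CC)CC)[C@](C)(O[Si](CC)(CC)CC)/C=C/C#CC1=CC(=O)[C@@](C)(O)[C@@H](O[Si](CC)(CC)CC)/C1=C/O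
F5 | step 16 | 5-unsubstituted protected azaphilone: 27 with H in place of Cl | CC[C@H](C)[C@H](O[Si](CC)(CC)CC)[C@](C)(O[Si](CC)(CC)CC)/C=C/C1=CC2=CC(=O)[C@@](C)(O)[C@@H](O[Si](CC)(CC)CC)C2=CO1
F6 | step 17 | pyrrolidine adduct of 26 at the alkyne terminus (enamine geometry not defined) | CC[C@H](C)[C@H](O[Si](CC)(CC)CC)[C@](C)(O[Si](CC)(CC)CC)/C=C/C(N1CCCC1)=CC2=C(Cl)C(=O)[C@@](C)(O)[C@@H](O[Si](CC)(CC)CC)/C2=C/O
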